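## Structural features

The target is a trans-fused decalin (labdane numbering). Ring A (C1–C5, C10) is saturated and carries a gem-dimethyl group at C4 and an angular methyl group at C10. Ring B (C5–C10) holds the C7=C8 alkene, conjugated with the carboxylic acid carbon C17 on C8. C9 carries a four-carbon chain (C11–C14) with a methyl branch at C13 and a primary isobutyrate at C14. Three contiguous stereocentres sit in the bicycle: C5 (α-H), the quaternary C10 (β-methyl) and C9 (β-chain, cis to the C10 methyl). The fourth, C13 (R), lies three bonds from C9 and cannot be controlled from the ring. The fragile groups are the isobutyrate (no saponification and no hard nucleophile once it is present) and the C9–H, which is allylic to the enoic acid and could be lost by alkene migration to C8=C9. The real difficulty is the quaternary C10 bonded to C5 next to the second quaternary carbon C4 (1,3-diaxial methyl groups), together with absolute control of C5, C9 and C10 in a ring system without a heteroatom handle. The key step exploits that ring B becomes a Diels–Alder cyclohexene once its alkene is moved to C6–C7: C5–C10 and C8–C9 are then the two σ bonds, C5=C6–C7=C8 the diene, C9=C10 the dienophile activated by C11 as a formyl group, and C1–C4 of ring A the tether.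

## Logic of the disconnections

**26 ⇒ 25.** No skeletal bond is cut; the saturated C11–C12 bond is traced back to a C11=C12 alkene so that the chain can be joined by olefination. The forward step must reduce a disubstituted alkene and leave the trisubstituted C7=C8 alkene conjugated with the acid untouched.

**25 ⇒ 24 ⇒ 22 ⇒ 21.** Again no skeletal bond is cut. The acid at C17 and the C7=C8 alkene are traced back to a silyl-protected hydroxymethyl group on C8 and an alkene at C6–C7. The gain is that ring B of 21 is the cyclohexene a [4+2] cycloaddition leaves behind. The forward steps need a desilylation that spares the isobutyrate, an oxidation, a base-mediated shift of the alkene towards C7=C8 only (secured because the dienolate of 23 can be protonated only at C8 or C6), and a chlorite oxidation.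

**21 ⇒ 15 + 20.** The C11=C12 bond is cut. This separates the bicyclic core from a small fragment that brings C13 from the chiral pool, so the remote stereocentre is bought and the route becomes convergent. The forward olefination needs the carbanion of 20 to add to the hindered formyl group of 15 faster than it attacks its own ester or enolises C9.

**15 ⇒ 14 (key).** C5–C10 and C8–C9 are cut in a retro-[4+2]. Both rings and all ring stereocentres are exchanged for an acyclic, achiral triene whose only stereochemical content is three alkene geometries. The forward step needs a Lewis acid able to activate a β,β-disubstituted enal, the formyl-endo/tether-exo transition state, and catalyst control of the enantiotopic face. The silyl group on O17 is a spectator; the bulkier, less basic tert-butyldiphenylsilyl ether is carried so that it neither binds the boron cation nor ionises.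

**14 ⇒ 13 ⇒ 10.** The C10–CH3 bond and the C9–C11 bond are cut, back to a terminal alkyne. The reason is geometric: the C9=C10 geometry fixes the C9/C10 relative configuration in 15, and olefination of a methyl ketone would give E/Z mixtures. Syn-methylmetalation of an alkyne gives the (E)-alkene by mechanism. The forward step must tolerate the dienyl silyl ether, and the oxidation must not isomerise the enal.

**10 ⇒ 9 ⇒ 8 ⇒ 6 + 7.** The C5=C6 bond is cut. One vinylogous phosphonate olefination brings C6, C7, C8 and C17 with (E,E) geometry from the commercial reagent 7. The demands are E,E-selectivity with a neopentylic aldehyde, then 1,2-reduction and silylation.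

**6 ⇒ 4 ⇒ 3 ⇒ 1 + 2.** The C3–C4 and C1–C10 bonds are cut, and the C5 aldehyde is traced to a nitrile. The quaternary C4 comes from alkylation of a tertiary nitrile anion; the nitrile is chosen over an ester because one hydride reduction gives the aldehyde. The pieces are 1, 2 and acetylide. The demands are displacement of bromide before chloride, SN2 of acetylide on the chloride, and partial reduction of the nitrile.

**20 ⇒ 19 ⇒ 18 ⇒ 16 + 17.** The C12–S bond and the ester C–O bond are cut. 16 supplies C12–C14 and the C13 stereocentre, which no step touches. The demands are S-alkylation, acylation, and oxidation to the sulfone without harming the ester.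

## Other disconnections considered

**Alternative 1:** The cut removes C8, that is the bonds C7–C8 and C8–C9, and leads to the trans-hydrindene A1 with a C7=C9 alkene bearing the protected chain. In the forward step dibromocarbene (CHBr3, KOt-Bu) adds to that alkene and AgOAc opens the adduct with ring expansion to the allylic acetate A2.
- In its favour: both operations are standard and strain-driven. The C8 vinyl bromide of A2 is a direct handle for C17 (carboxylation or carbonylation), which is a better way to bring in the acid carbon than the four-step adjustment of the chosen plan. In precedent for the key transformation itself it is also the better of the two.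
- Against it here: the key step creates no permanent stereocentre. A1, with the quaternary C10 beside C4 in a strained trans-hydrindane, is as hard to make enantiopure as the decalin itself. After expansion the alkene lies at C8=C9, so C9–H must still be set by a reductive allylic transposition of uncertain facial control.
- Comparison: one ring from an already bicyclic precursor, against two rings and three permanent stereocentres from an acyclic triene. The mechanism is more secure but the C9 problem is postponed. Step economy is worse.

**Alternative 2:** The cut is at C4–C5 and C9–C10 and leads to the acyclic (S)-epoxide A3, whose chain ends in a (Z)-silyl enol ether. In the forward step MeAlCl2 opens the epoxide and a chair–chair cation–alkene cascade closes both rings, giving the hydroxy ketone A4.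
- In its favour: this reaction class suits exactly this substitution pattern. Cation–alkene closure forms the congested C4–C5 and C9–C10 bonds with little steric penalty, where it is better than the chosen plan, whose cycloaddition must force C5 onto a fully substituted carbon. It is equal in rings and stereocentres created. The C8 ketone of A4 can reach the unsaturated acid by triflation towards C7 and carbonylation, so the endgame is about equal in length.
- Against it here: A4 carries a 3β-hydroxyl that the target lacks, so two deoxygenation steps are added. A3 needs an enantioselective epoxidation and a geometrically pure, acid-labile silyl enol ether that must survive until the cascade reaches it.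
- Comparison: better precedent, somewhat worse step and redox economy. The chosen plan makes no functional group that has to be removed.

**Alternative 3:** The cut is at C9–C10 alone and leads to the monocyclic acetoxy enoate A5 (ring A with a C1=C10 alkene). In the forward step Fe(acac)3 and PhSiH3 deliver a hydrogen atom to C1; the tertiary C10 radical adds 6-endo to C9 of the enoate, and the resulting ester enolate expels the C7 acetate to give the ester A6.
- In its favour: radicals form bonds to quaternary carbon easily, which is better than the chosen plan for C10. A6 already has the C7=C8 enoate at the right oxidation level, which is better than the chosen plan after the key step.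
- Against it here: only one ring is closed. A5 needs its C5 stereocentre from elsewhere. The C9 configuration and the ring fusion rest on substrate control in a slow 6-endo addition to a β-substituted acceptor, with simple reduction of either alkene as competition. The methyl ester must be hydrolysed before the isobutyrate is installed, which forces a protecting-group exchange at C14.
- Comparison: one ring and two stereocentres, against two rings and three. The mechanism suits congestion but is not catalyst-controlled. The route is longer before the key step and about equal after it.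

Key step: step 9

Assumption: the enal is taken to bind the boron cation in the usual way for enals (formyl C–H···O contact, s-trans C=C over the neighbouring phenyl group). On that model the catalyst from (R)-α,α-diphenylprolinol leaves the C9 Si face open, which leads to the 10β-methyl series; if the sense proved opposite, the (S)-catalyst would be used with no other change.

## Route

Step 1
Reactants: 1 2-methylpropanenitrile (isobutyronitrile); 2 1-bromo-3-chloropropane
Product: 3 5-chloro-2,2-dimethylpentanenitrile
Conditions: LiN(i-Pr)2 (1.05 equiv), THF, −78 °C; then 2 (1.3 equiv), −78 °C → rt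
Reagents that add atoms: none
Why: Alkylation of a tertiary nitrile anion forms C3–C4 and makes C4 quaternary; bromide is displaced far faster than chloride, so the chloride remains as the handle for step 2.

Step 2
Reactants: 3
Product: 4 2,2-dimethylhept-6-ynenitrile
Conditions: LiC≡CH·H2NCH2CH2NH2 (1.5 equiv), DMSO, 10 °C → rt
Reagents that add atoms: lithium acetylide–ethylenediamine complex, [Li+].[C-]#C.NCCN
Why: SN2 displacement of a primary chloride by acetylide forms C1–C10; the nitrile has no α-hydrogen and is too hindered to add the acetylide.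

Step 3
Reactants: 4
Product: 6 2,2-dimethylhept-6-ynal, via iminoalane 5 (not isolated)
Conditions: i-Bu2AlH (1.2 equiv), CH2Cl2, −78 → 0 °C; then 1 M HCl, 0 °C
Reagents that add atoms: water, O
Why: Partial reduction of a nitrile: one hydride gives the N-aluminated aldimine 5, which resists further reduction and is hydrolysed in the work-up; the aldehyde cannot enolise and the terminal alkyne is inert at this temperature.

Step 4
Reactants: 6; 7 triethyl 4-phosphonocrotonate
Product: 8 ethyl (2E,4E)-6,6-dimethylundeca-2,4-dien-10-ynoate
Conditions: 7 (1.3 equiv), LiN(SiMe3)2 (1.25 equiv), THF, −78 °C; then 6, −78 → 0 °C; aq. NH4Cl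
Reagents that add atoms: none
Why: Vinylogous Horner–Wadsworth–Emmons olefination forms C5=C6 and should give the (E,E)-dienoate with a non-enolisable neopentylic aldehyde; the stabilised phosphonate anion is too weak a base to deprotonate the alkyne.

Step 5
Reactants: 8
Product: 9 (2E,4E)-6,6-dimethylundeca-2,4-dien-10-yn-1-ol
Conditions: i-Bu2AlH (2.3 equiv), CH2Cl2, −78 °C; aq. potassium sodium tartrate
Reagents that add atoms: none
Why: 1,2-Reduction of a conjugated ester by i-Bu2AlH at low temperature, with no conjugate reduction and no reaction at the alkyne.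

Step 6
Reactants: 9
Product: 10 tert-butyl{[(2E,4E)-6,6-dimethylundeca-2,4-dien-10-yn-1-yl]oxy}diphenylsilane
Conditions: TBDPSCl (1.1 equiv), imidazole (2 equiv), CH2Cl2, 0 °C → rt
Reagents that add atoms: tert-butyl(chloro)diphenylsilane, CC(C)(C)[Si](Cl)(c1ccccc1)c1ccccc1
Why: Silylation of a primary alcohol; the TBDPS ether is a poor Lewis base and far more acid-stable than a TBS ether, which matters for the Lewis acids of steps 7 and 9.

Step 7
Reactants: 10
Product: 13 (2E,8E,10E)-12-[(tert-butyldiphenylsilyl)oxy]-3,7,7-trimethyldodeca-2,8,10-trien-1-ol, via alkenyldimethylalane 11 (not isolated), via lithium alkenylaluminate 12 (not isolated)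
Conditions: Me3Al (2.5 equiv), Cp2ZrCl2 (0.25 equiv), CH2Cl2, 0 °C → rt; volatiles removed; n-BuLi, hexane/THF, −78 → 0 °C; (CH2O)n, rt; aq. potassium sodium tartrate
Reagents that add atoms: trimethylaluminium, C[Al](C)C; paraformaldehyde (as formaldehyde), C=O
Why: Negishi zirconium-catalysed methylalumination adds CH3 and Al syn across the terminal alkyne with aluminium on the terminal carbon, and the aluminate 12 adds to formaldehyde with retention; the (E)-geometry of C9=C10 (C11 cis to the new methyl group) is therefore fixed by mechanism.

Step 8
Reactants: 13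
Product: 14 (2E,8E,10E)-12-[(tert-butyldiphenylsilyl)oxy]-3,7,7-trimethyldodeca-2,8,10-trienal
Conditions: MnO2 (15 equiv), CH2Cl2, rt
Reagents that add atoms: none
Why: Allylic oxidation on activated MnO2 under neutral heterogeneous conditions should leave the enal geometry, the diene and the silyl ether untouched.

Step 9
Reactants: 14
Product: 15 (1S,2S,4aS,8aS)-2-{[(tert-butyldiphenylsilyl)oxy]methyl}-5,5,8a-trimethyl-1,2,4a,5,6,7,8,8a-octahydronaphthalene-1-carbaldehyde (labdane numbering: 5α-H; 8β-CH2OTBDPS; 9β-CHO; 10β-CH3; C6=C7)
Conditions: oxazaborolidinium triflimide from (R)-α,α-diphenylprolinol, (o-TolBO)3 and HNTf2 (20 mol %), CH2Cl2, −78 → −20 °C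
Reagents that add atoms: none
Why: Proposed new method: coordination of the formyl oxygen of 14 to the boron cation (anti to C9, formyl C–H···O contact to the ring oxygen) should make the β,β-disubstituted (E)-enal electron-poor enough for the tethered (E,E)-diene to add in a concerted, asynchronous [4+2] that forms C5–C10 and C8–C9; the closest known reaction type is the oxazaborolidinium-catalysed intramolecular Diels–Alder reaction of (E)-trienals whose dienophile has no β-methyl group, and the new element is the fully substituted carbon that becomes C10. Ring B is closed by the cycloaddition itself (six-membered, both new bonds in the ring), and ring A by the C5–C10 bond through the C1–C4 tether in the 1,7,9-decatriene mode with a chair-like tether. C10 relative to C9 follows from suprafacial addition to the (E)-enal secured in step 7, which puts the C10 methyl cis to C9–C11. The C5/C10 trans fusion follows from the formyl group, with the catalyst on it, lying under the diene (endo) while the tether points away (exo). The temporary C8 centre follows from the (E,E)-diene, which places C17 cis to C4 on ring B (8β). The absolute configuration follows from the phenyl group of the (R)-catalyst covering the C9 Re face of the s-trans enal, so the diene adds to the Si face. The step needs endo over exo selectivity and face selectivity against the developing 1,3-diaxial contact of the C10 and C4 methyl groups; Lewis-acid binding (stronger endo preference), the gem-dimethyl group on the tether (reactive rotamer) and the weakly basic TBDPS ether (no competition for boron, no ionisation) are what the substrate offers to secure them.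

Step 10
Reactants: 16 (2S)-3-bromo-2-methylpropan-1-ol; 17 1-phenyl-1H-tetrazole-5-thiol
Product: 18 (2S)-2-methyl-3-[(1-phenyl-1H-tetrazol-5-yl)sulfanyl]propan-1-ol
Conditions: K2CO3 (1.5 equiv), acetone, reflux
Reagents that add atoms: none
Why: S-Alkylation of the thiolate by the primary bromide forms the C12–S bond; the stereocentre is not involved and the soft thiolate outruns any oxetane formation.

Step 11
Reactants: 18
Product: 19 (2S)-2-methyl-3-[(1-phenyl-1H-tetrazol-5-yl)sulfanyl]propyl 2-methylpropanoate
Conditions: i-PrCOCl (1.2 equiv), Et3N (1.5 equiv), DMAP (cat.), CH2Cl2, 0 °C → rt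
Reagents that add atoms: 2-methylpropanoyl chloride, CC(C)C(Cl)=O
Why: Acylation of a primary alcohol installs the isobutyrate of the target at the outset, so no late differentiation of O14 and O17 is needed.

Step 12
Reactants: 19
Product: 20 (2S)-2-methyl-3-[(1-phenyl-1H-tetrazol-5-yl)sulfonyl]propyl 2-methylpropanoate
Conditions: (NH4)6Mo7O24·4H2O (10 mol %), 30% aq. H2O2 (6 equiv), EtOH, 0 °C → rt
Reagents that add atoms: hydrogen peroxide, OO
Why: Molybdate-catalysed oxidation of the sulfide to the sulfone by H2O2; the ester is inert under these near-neutral conditions.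

Step 13
Reactants: 15; 20
Product: 21 (2R,3E)-4-[(1S,2S,4aS,8aR)-2-{[(tert-butyldiphenylsilyl)oxy]methyl}-5,5,8a-trimethyl-1,2,4a,5,6,7,8,8a-octahydronaphthalen-1-yl]-2-methylbut-3-en-1-yl 2-methylpropanoate
Conditions: 15 and 20 (1.4 equiv) in THF, −78 °C; KN(SiMe3)2 (1.35 equiv) added slowly (Barbier mode); −78 °C → rt; aq. NH4Cl
Reagents that add atoms: none
Why: Julia–Kocienski olefination: the sulfonyl carbanion adds to the formyl group, and Smiles rearrangement with loss of SO2 and the tetrazololate gives the C11=C12 alkene, whose geometry does not matter because it is reduced in step 17. Generating the carbanion in the presence of the aldehyde keeps its lifetime short, which protects the ester and C9.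

Step 14
Reactants: 21
Product: 22 (2R,3E)-4-[(1S,2S,4aS,8aR)-2-(hydroxymethyl)-5,5,8a-trimethyl-1,2,4a,5,6,7,8,8a-octahydronaphthalen-1-yl]-2-methylbut-3-en-1-yl 2-methylpropanoate
Conditions: Bu4NF (1.5 equiv), AcOH (1.5 equiv), THF, 0 °C → rt
Reagents that add atoms: none
Why: Fluoride cleavage of the silyl ether; buffering with AcOH keeps the medium from becoming basic enough to cleave or transfer the isobutyrate.

Step 15
Reactants: 22
Product: 24 (2R,3E)-4-[(1R,4aS,8aS)-2-formyl-5,5,8a-trimethyl-1,4,4a,5,6,7,8,8a-octahydronaphthalen-1-yl]-2-methylbut-3-en-1-yl 2-methylpropanoate, via β,γ-unsaturated aldehyde 23 (not isolated)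
Conditions: DMP (1.3 equiv), CH2Cl2, 0 °C → rt; then DBU (4 equiv), rt
Reagents that add atoms: none
Why: Dess–Martin oxidation gives the β,γ-unsaturated aldehyde 23. DBU removes the C8–H (α to the formyl group and allylic) and the dienolate is protonated at C6, giving the conjugated C7=C8 enal and erasing the temporary C8 centre. C9–H is not activated by the carbonyl group and should not epimerise.

Step 16
Reactants: 24
Product: 25 (1R,4aS,8aS)-5,5,8a-trimethyl-1-[(1E,3R)-3-methyl-4-(2-methylpropanoyloxy)but-1-en-1-yl]-1,4,4a,5,6,7,8,8a-octahydronaphthalene-2-carboxylic acid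
Conditions: NaClO2 (3 equiv), NaH2PO4 (3 equiv), 2-methylbut-2-ene (20 equiv), t-BuOH/H2O, 0 °C → rt
Reagents that add atoms: sodium chlorite, [Na+].[O-]Cl=O
Why: Pinnick oxidation of the enal to the enoic acid under buffered conditions; the alkene scavenger takes up HOCl, so the C11=C12 alkene and the ester are spared.

Step 17
Reactants: 25
Product: 26 (1R,4aS,8aS)-5,5,8a-trimethyl-1-[(3R)-3-methyl-4-(2-methylpropanoyloxy)butyl]-1,4,4a,5,6,7,8,8a-octahydronaphthalene-2-carboxylic acid (target)
Conditions: 2-O2NC6H4SO2NHNH2 (10 equiv, in portions), Et3N (20 equiv), CH2Cl2, rt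
Reagents that add atoms: none
Why: Diimide reduction: concerted syn transfer of two hydrogens, whose rate falls steeply with alkene substitution, so the disubstituted C11=C12 alkene should be reduced while the trisubstituted, conjugated C7=C8 alkene of the carboxylate stays. No metal is present, so no isomerisation or ester cleavage is expected.

## Compound list

1 | 2-methylpropanenitrile (isobutyronitrile) | CC(C)C#N | starting material
2 | 1-bromo-3-chloropropane | ClCCCBr | starting material
3 | 5-chloro-2,2-dimethylpentanenitrile | N#CC(C)(C)CCCCl | intermediate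
4 | 2,2-dimethylhept-6-ynenitrile | N#CC(C)(C)CCCC#C | intermediate
5 | N-(diisobutylalumanyl)-2,2-dimethylhept-6-yn-1-imine | CC(C)C[Al](CC(C)C)N=CC(C)(C)CCCC#C | intermediate (not isolated)
6 | 2,2-dimethylhept-6-ynal | O=CC(C)(C)CCCC#C | intermediate
7 | triethyl 4-phosphonocrotonate | CCOC(=O)/C=C/CP(=O)(OCC)OCC | starting material
8 | ethyl (2E,4E)-6,6-dimethylundeca-2,4-dien-10-ynoate | CCOC(=O)/C=C/C=C/C(C)(C)CCCC#C | intermediate
9 | (2E,4E)-6,6-dimethylundeca-2,4-dien-10-yn-1-ol | OC/C=C/C=C/C(C)(C)CCCC#C | intermediate
10 | tert-butyl{[(2E,4E)-6,6-dimethylundeca-2,4-dien-10-yn-1-yl]oxy}diphenylsilane | C#CCCCC(C)(C)/C=C/C=C/CO[Si](c1ccccc1)(c1ccccc1)C(C)(C)C | intermediate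
11 | dimethyl{(1E,7E,9E)-11-[(tert-butyldiphenylsilyl)oxy]-2,6,6-trimethylundeca-1,7,9-trien-1-yl}alumane | C[Al](C)/C=C(\C)CCCC(C)(C)/C=C/C=C/CO[Si](c1ccccc1)(c1ccccc1)C(C)(C)C | intermediate (not isolated)
12 | lithium butyl(dimethyl){(1E,7E,9E)-11-[(tert-butyldiphenylsilyl)oxy]-2,6,6-trimethylundeca-1,7,9-trien-1-yl}aluminate | [Li+].CCCC[Al-](C)(C)/C=C(\C)CCCC(C)(C)/C=C/C=C/CO[Si](c1ccccc1)(c1ccccc1)C(C)(C)C | intermediate (not isolated)
13 | (2E,8E,10E)-12-[(tert-butyldiphenylsilyl)oxy]-3,7,7-trimethyldodeca-2,8,10-trien-1-ol | OC/C=C(\C)CCCC(C)(C)/C=C/C=C/CO[Si](c1ccccc1)(c1ccccc1)C(C)(C)C | intermediate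
14 | (2E,8E,10E)-12-[(tert-butyldiphenylsilyl)oxy]-3,7,7-trimethyldodeca-2,8,10-trienal | O=C/C=C(\C)CCCC(C)(C)/C=C/C=C/CO[Si](c1ccccc1)(c1ccccc1)C(C)(C)C | intermediate (precursor of the key step)
15 | (1S,2S,4aS,8aS)-2-{[(tert-butyldiphenylsilyl)oxy]methyl}-5,5,8a-trimethyl-1,2,4a,5,6,7,8,8a-octahydronaphthalene-1-carbaldehyde | O=C[C@H]1[C@@H](CO[Si](c3ccccc3)(c3ccccc3)C(C)(C)C)C=C[C@H]2C(C)(C)CCC[C@]12C | intermediate (product of the key step)
16 | (2S)-3-bromo-2-methylpropan-1-ol | OC[C@H](C)CBr | starting material
17 | 1-phenyl-1H-tetrazole-5-thiol | Sc1nnnn1-c1ccccc1 | starting material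
18 | (2S)-2-methyl-3-[(1-phenyl-1H-tetrazol-5-yl)sulfanyl]propan-1-ol | OC[C@H](C)CSc1nnnn1-c1ccccc1 | intermediate
19 | (2S)-2-methyl-3-[(1-phenyl-1H-tetrazol-5-yl)sulfanyl]propyl 2-methylpropanoate | CC(C)C(=O)OC[C@H](C)CSc1nnnn1-c1ccccc1 | intermediate
20 | (2S)-2-methyl-3-[(1-phenyl-1H-tetrazol-5-yl)sulfonyl]propyl 2-methylpropanoate | CC(C)C(=O)OC[C@H](C)CS(=O)(=O)c1nnnn1-c1ccccc1 | intermediate
21 | (2R,3E)-4-[(1S,2S,4aS,8aR)-2-{[(tert-butyldiphenylsilyl)oxy]methyl}-5,5,8a-trimethyl-1,2,4a,5,6,7,8,8a-octahydronaphthalen-1-yl]-2-methylbut-3-en-1-yl 2-methylpropanoate | CC(C)C(=O)OC[C@H](C)/C=C/[C@H]1[C@@H](CO[Si](c3ccccc3)(c3ccccc3)C(C)(C)C)C=C[C@H]2C(C)(C)CCC[C@]12C | intermediate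
22 | (2R,3E)-4-[(1S,2S,4aS,8aR)-2-(hydroxymethyl)-5,5,8a-trimethyl-1,2,4a,5,6,7,8,8a-octahydronaphthalen-1-yl]-2-methylbut-3-en-1-yl 2-methylpropanoate | CC(C)C(=O)OC[C@H](C)/C=C/[C@H]1[C@@H](CO)C=C[C@H]2C(C)(C)CCC[C@]12C | intermediate
23 | (2R,3E)-4-[(1S,2S,4aS,8aR)-2-formyl-5,5,8a-trimethyl-1,2,4a,5,6,7,8,8a-octahydronaphthalen-1-yl]-2-methylbut-3-en-1-yl 2-methylpropanoate | CC(C)C(=O)OC[C@H](C)/C=C/[C@H]1[C@@H](C=O)C=C[C@H]2C(C)(C)CCC[C@]12C | intermediate (not isolated)
24 | (2R,3E)-4-[(1R,4aS,8aS)-2-formyl-5,5,8a-trimethyl-1,4,4a,5,6,7,8,8a-octahydronaphthalen-1-yl]-2-methylbut-3-en-1-yl 2-methylpropanoate | CC(C)C(=O)OC[C@H](C)/C=C/[C@H]1C(C=O)=CC[C@H]2C(C)(C)CCC[C@]12C | intermediate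
25 | (1R,4aS,8aS)-5,5,8a-trimethyl-1-[(1E,3R)-3-methyl-4-(2-methylpropanoyloxy)but-1-en-1-yl]-1,4,4a,5,6,7,8,8a-octahydronaphthalene-2-carboxylic acid | CC(C)C(=O)OC[C@H](C)/C=C/[C@H]1C(C(=O)O)=CC[C@H]2C(C)(C)CCC[C@]12C | intermediate
26 | (1R,4aS,8aS)-5,5,8a-trimethyl-1-[(3R)-3-methyl-4-(2-methylpropanoyloxy)butyl]-1,4,4a,5,6,7,8,8a-octahydronaphthalene-2-carboxylic acid | CC(C)C(=O)OC[C@H](C)CC[C@H]1C(C(=O)O)=CC[C@H]2C(C)(C)CCC[C@]12C | target

## Step count and least certain steps

Total: 17 steps. Longest linear sequence: 14 steps (steps 1–9 and 13–17); the sulfone 20 is made in steps 10–12.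

**Step 9 (key step, proposed new method).** Most likely failure: the β,β-disubstituted enal may be too unreactive at the temperatures at which the catalyst discriminates. The endo preference may also be lost, because only the formyl-endo/tether-exo transition state carries the C10/C4 methyl–methyl 1,3-diaxial contact, and this would leak into the cis-fused series. Ionisation of the dienyl ether by the strong Lewis acid is the third concern. The fallback uses known chemistry, an auxiliary-controlled, Lewis-acid-promoted intramolecular Diels–Alder reaction of a trienimide; it sets out from 14 and comes back at 15. 14 is oxidised (NaClO2, NaH2PO4, 2-methylbut-2-ene) to the trienoic acid F1. Its mixed pivalic anhydride (t-BuCOCl, Et3N) acylates lithiated (4S)-4-benzyl-1,3-oxazolidin-2-one to give the trienimide F2. Me2AlCl (1.4 equiv, CH2Cl2, −30 °C) chelates both imide carbonyl groups; the cationic complex is a much stronger dienophile and should close to the imide cycloadduct F3, the benzyl group covering the C9 Re face so that the same Si-face, endo addition results. LiBH4 (THF, MeOH) then releases the auxiliary and gives the C11 alcohol F4, and DMP oxidation returns 15.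

**Step 13.** Most likely failure: the metallated sulfone may transfer its own isobutyryl group to carbon through a five-membered transition state, or may enolise the hindered aldehyde (loss of C9 configuration, recovered aldehyde), faster than it adds. The fallback keeps the ester out of the carbanion step; it sets out from 18 and 15 and comes back at 21. 18 is silylated (TBSCl, imidazole) to the silyl ether F5 and oxidised ((NH4)6Mo7O24·4H2O, H2O2) to the silyloxy sulfone F6. F6 is joined with 15 under the conditions of step 13 to give the bis-silyl ether F7. PPTS in MeOH removes only the primary TBS group to give the C14 alcohol F8, which is acylated (i-PrCOCl, pyridine, DMAP) to 21.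

**Step 17.** Most likely failure: slow hydrogen transfer to a trans-disubstituted alkene flanked by two tertiary carbons, so that conversion stalls or the large excess of diimide begins to reduce the conjugated alkene. The fallback never makes the chain alkene; it sets out from 15 and comes back at 26. 15 is reduced (NaBH4, MeOH) to the C11 alcohol F4 and converted (I2, PPh3, imidazole) into the primary iodide F9. 16 is acylated (i-PrCOCl, Et3N) to the bromo ester F10, and zinc insertion (Zn, LiCl, THF, 50 °C) gives the alkylzinc bromide F11. Negishi alkyl–alkyl coupling of F9 with F11 (Pd2(dba)3, PCyp3, N-methylimidazole, THF/NMP) gives the saturated-chain ester F12. The C17 sequence of steps 14–16 is then run unchanged through the alcohol F13, the β,γ-unsaturated aldehyde F14 and the conjugated enal F15, whose chlorite oxidation gives 26.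

**Step 7.** Most likely failure: ionisation of the dienyl silyl ether by Me3Al or the cationic zirconium species, or incomplete capture of the alkenylaluminate by formaldehyde, which would leave the protonated alkene. The fallback trades guaranteed geometry for a separation; it sets out from 10 and comes back at 13. Hydration of the alkyne ((Ph3P)AuNTf2 cat., aqueous MeOH) gives the methyl ketone F16. Horner–Wadsworth–Emmons reaction with triethyl phosphonoacetate (NaH, THF) gives the ethyl enoate F17, from which the minor (Z) isomer must be removed by chromatography. Reduction with i-Bu2AlH then gives 13.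

## Further compounds

F1 | step 9 | (2E,8E,10E)-12-[(tert-butyldiphenylsilyl)oxy]-3,7,7-trimethyldodeca-2,8,10-trienoic acid | OC(=O)/C=C(\C)CCCC(C)(C)/C=C/C=C/CO[Si](c1ccccc1)(c1ccccc1)C(C)(C)C
F2 | step 9 | (4S)-4-benzyl-3-{(2E,8E,10E)-12-[(tert-butyldiphenylsilyl)oxy]-3,7,7-trimethyldodeca-2,8,10-trienoyl}-1,3-oxazolidin-2-one | O=C1OC[C@H](Cc2ccccc2)N1C(=O)/C=C(\C)CCCC(C)(C)/C=C/C=C/CO[Si](c1ccccc1)(c1ccccc1)C(C)(C)C
F3 | step 9 | imide cycloadduct (ring system and configuration of 15, C11 as the N-acyl carbonyl of the (4S)-4-benzyloxazolidinone) | O=C1OC[C@H](Cc2ccccc2)N1C(=O)[C@H]1[C@@H](CO[Si](c3ccccc3)(c3ccccc3)C(C)(C)C)C=C[C@H]2C(C)(C)CCC[C@]12C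
F4 | step 9 | C11 alcohol (15 with CH2OH in place of CHO) | OC[C@H]1[C@@H](CO[Si](c3ccccc3)(c3ccccc3)C(C)(C)C)C=C[C@H]2C(C)(C)CCC[C@]12C
F5 | step 13 | 5-{[(2S)-3-(tert-butyldimethylsilyloxy)-2-methylpropyl]sulfanyl}-1-phenyl-1H-tetrazole | CC(C)(C)[Si](C)(C)OC[C@H](C)CSc1nnnn1-c1ccccc1
F6 | step 13 | 5-{[(2S)-3-(tert-butyldimethylsilyloxy)-2-methylpropyl]sulfonyl}-1-phenyl-1H-tetrazole | CC(C)(C)[Si](C)(C)OC[C@H](C)CS(=O)(=O)c1nnnn1-c1ccccc1
F7 | step 13 | bis-silyl ether (21 with OTBS in place of the isobutyrate) | CC(C)(C)[Si](C)(C)OC[C@H](C)/C=C/[C@H]1[C@@H](CO[Si](c3ccccc3)(c3ccccc3)C(C)(C)C)C=C[C@H]2C(C)(C)CCC[C@]12C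
F8 | step 13 | C14 alcohol (21 with OH in place of the isobutyrate) | OC[C@H](C)/C=C/[C@H]1[C@@H](CO[Si](c3ccccc3)(c3ccccc3)C(C)(C)C)C=C[C@H]2C(C)(C)CCC[C@]12C
F9 | step 17 | C11 iodide (15 with CH2I in place of CHO) | IC[C@H]1[C@@H](CO[Si](c3ccccc3)(c3ccccc3)C(C)(C)C)C=C[C@H]2C(C)(C)CCC[C@]12C
F10 | step 17 | (2S)-3-bromo-2-methylpropyl 2-methylpropanoate | CC(C)C(=O)OC[C@H](C)CBr
F11 | step 17 | [(2S)-2-methyl-3-(2-methylpropanoyloxy)propyl]zinc bromide | CC(C)C(=O)OC[C@H](C)C[Zn]Br
F12 | step 17 | saturated-chain ester (11,12-dihydro-21) | CC(C)C(=O)OC[C@H](C)CC[C@H]1[C@@H](CO[Si](c3ccccc3)(c3ccccc3)C(C)(C)C)C=C[C@H]2C(C)(C)CCC[C@]12C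
F13 | step 17 | saturated-chain alcohol (11,12-dihydro-22) | CC(C)C(=O)OC[C@H](C)CC[C@H]1[C@@H](CO)C=C[C@H]2C(C)(C)CCC[C@]12C
F14 | step 17 | saturated-chain β,γ-unsaturated aldehyde (11,12-dihydro-23) | CC(C)C(=O)OC[C@H](C)CC[C@H]1[C@@H](C=O)C=C[C@H]2C(C)(C)CCC[C@]12C
F15 | step 17 | saturated-chain conjugated enal (11,12-dihydro-24) | CC(C)C(=O)OC[C@H](C)CC[C@H]1C(C=O)=CC[C@H]2C(C)(C)CCC[C@]12C
F16 | step 7 | (7E,9E)-11-[(tert-butyldiphenylsilyl)oxy]-6,6-dimethylundeca-7,9-dien-2-one | CC(=O)CCCC(C)(C)/C=C/C=C/CO[Si](c1ccccc1)(c1ccccc1)C(C)(C)C
F17 | step 7 | ethyl (2E,8E,10E)-12-[(tert-butyldiphenylsilyl)oxy]-3,7,7-trimethyldodeca-2,8,10-trienoate | CCOC(=O)/C=C(\C)CCCC(C)(C)/C=C/C=C/CO[Si](c1ccccc1)(c1ccccc1)C(C)(C)C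
A1 | alternative 1 | trans-hydrindene with C7=C9 alkene and TBDPS-protected chain on C9 | CC(C)(C)[Si](c1ccccc1)(c1ccccc1)OC[C@H](C)CCC1=CC[C@H]2C(C)(C)CCC[C@]12C
A2 | alternative 1 | 7α-acetoxy-8-bromo decalin with C8=C9 alkene | CC(C)(C)[Si](c1ccccc1)(c1ccccc1)OC[C@H](C)CCC1=C(Br)[C@H](OC(C)=O)C[C@H]2C(C)(C)CCC[C@]12C
A3 | alternative 2 | (S)-epoxy (E)-alkene (Z)-silyl enol ether with TBDPS-protected chain | CC1(C)O[C@H]1CC/C(C)=C/CC/C(O[Si](C)(C)C(C)(C)C)=C/CC[C@@H](C)CO[Si](c1ccccc1)(c1ccccc1)C(C)(C)C
A4 | alternative 2 | 3β-hydroxy C8-keto trans-decalin with 9β chain | CC(C)(C)[Si](c1ccccc1)(c1ccccc1)OC[C@H](C)CC[C@H]1C(=O)CC[C@H]2C(C)(C)[C@@H](O)CC[C@]12C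
A5 | alternative 3 | ring-A cyclohexene (C1=C10) with C5 side arm carrying the C7 acetate and the C8=C9 enoate (C7 either epimer) | CC1=CCCC(C)(C)[C@@H]1CC(OC(C)=O)/C(C(=O)OC)=C/CC[C@@H](C)CO[Si](c1ccccc1)(c1ccccc1)C(C)(C)C
A6 | alternative 3 | methyl ester of the target acid skeleton with TBDPS-protected chain | CC(C)(C)[Si](c1ccccc1)(c1ccccc1)OC[C@H](C)CC[C@H]1C(C(=O)OC)=CC[C@H]2C(C)(C)CCC[C@]12C
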